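**Retrosynthetic overview**
1. Target 22 ⇐ 21 by hydrolysis of the C18/C19 acetonide; the butenolide ring (C13–C16) of 21 ⇐ ring-closing metathesis of the allyl 2-alkylacrylate 20.
2. 20 ⇐ aldehyde 14 + sulfone acrylate 19, cutting C8–C9 (ring B) and C11–C12 in one radical relay. The enabling feature: C8 is the α-carbon of the C17 formyl group and sits trans-1,2 in ring B to C9, whose C11–C12 link ends at the lactone α-carbon C13. A C8 enaminyl radical can therefore add 6-exo to a C9=C11 vinyl group on C10, and the C11 radical can collect C12–C16 from an acrylate.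
3. 14 ⇐ vinyl ketone 11 (Wolff–Kishner at C1, acetal exchange) ⇐ enone 5 (copper-catalysed asymmetric conjugate addition at C5, aldol trap at C10, dehydration) ⇐ 2 + 3 (Robinson annulation; C4 carries both hydroxymethyl carbons as a spiro-acetonide).
4. Order of ring formation: ring A (step 2), ring B (step 9), butenolide ring (step 10).

Key step: step 9

Remark: atoms are numbered as in labdanes (C1–C10 decalin carbons, C11–C16 side chain and lactone, C17 formyl carbon, C18/C19 hydroxymethyl carbons, C20 methyl); the target is the (5S,8S,9R,10S) enantiomer of the ent-labdane series, and compounds 1, 3, 6, 7, 15, 16 and 18 are taken as commercial.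

Step 1
Reactants: 1 (2,2-dimethyl-1,3-dioxan-5-yl)methanol
Product: 2 2,2-dimethyl-1,3-dioxane-5-carbaldehyde
Conditions: TEMPO (10 mol%), PhI(OAc)2 (1.1 equiv), CH2Cl2, 20 °C
Reagents that add atoms: none
Why: Oxoammonium-mediated (TEMPO/PhI(OAc)2) alcohol oxidation should stop at the aldehyde and is mild enough for the acetonide; no stereocentre is involved.

Step 2
Reactants: 2 2,2-dimethyl-1,3-dioxane-5-carbaldehyde; 3 pent-1-en-3-one (ethyl vinyl ketone)
Product: 5 3,3,8-trimethyl-2,4-dioxaspiro[5.5]undec-7-en-9-one, via keto aldehyde 4 (not isolated)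
Conditions: pyrrolidine (20 mol%), AcOH (20 mol%), toluene, 20 → 60 °C; then KOH, MeOH, 60 °C
Reagents that add atoms: none
Why: Robinson annulation: enamine Michael addition of the α-branched aldehyde to the enone forms C3–C4 and the quaternary C4, and because the aldehyde of 4 then has no α-hydrogen, aldol condensation can only close ring A by attack of the ethyl CH2 (C10) on the formyl carbon (C5), giving the achiral 2-methyl enone.

Step 3
Reactants: 5 3,3,8-trimethyl-2,4-dioxaspiro[5.5]undec-7-en-9-one; 6 4-chloro-1,1-dimethoxybutane; 7 acetaldehyde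
Product: 10 (7R,8R)-7-(4,4-dimethoxybutyl)-8-(1-hydroxyethyl)-3,3,8-trimethyl-2,4-dioxaspiro[5.5]undecan-9-one (carbinol epimers), via Grignard reagent 8 (not isolated), via magnesium enolate 9 (not isolated)
Conditions: 6, Mg, THF, 50 °C; then 5, Cu(OTf)2 (5 mol%), chiral imidazolinium NHC precursor (6 mol%, enantiomer chosen for 7R), Et2O, −30 °C; then 7 (3 equiv), −78 °C; aq. NH4Cl
Reagents that add atoms: none
Why: Copper-catalysed asymmetric conjugate addition of a Grignard reagent to a 2-substituted cyclohexenone with in situ trapping of the magnesium enolate is established chemistry; the chiral copper–NHC complex should set C5, and the aldol addition of enolate 9 to acetaldehyde should occur at C10 anti to the C5 chain (held pseudo-axial by A(1,2) strain with the C10 methyl group), placing the future C9 trans to C6 and the methyl group cis, while the carbinol configuration is irrelevant.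

Step 4
Reactants: 10 (7R,8R)-7-(4,4-dimethoxybutyl)-8-(1-hydroxyethyl)-3,3,8-trimethyl-2,4-dioxaspiro[5.5]undecan-9-one
Product: 11 (7R,8S)-7-(4,4-dimethoxybutyl)-8-ethenyl-3,3,8-trimethyl-2,4-dioxaspiro[5.5]undecan-9-one
Conditions: Burgess reagent (1.5 equiv), toluene, 70 °C
Reagents that add atoms: none
Why: Burgess dehydration (syn elimination of the sulfamate ester): C10 is quaternary, so only the methyl group offers β-hydrogens and the terminal C9=C11 vinyl group should form, and the neutral conditions avoid retro-aldol cleavage.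

Step 5
Reactants: 11 (7R,8S)-7-(4,4-dimethoxybutyl)-8-ethenyl-3,3,8-trimethyl-2,4-dioxaspiro[5.5]undecan-9-one
Product: 13 (7S,8S)-7-(4,4-dimethoxybutyl)-8-ethenyl-3,3,8-trimethyl-2,4-dioxaspiro[5.5]undecane, via hydrazone 12 (not isolated)
Conditions: N2H4·H2O, KOH, diethylene glycol, 130 → 200 °C, argon
Reagents that add atoms: none
Why: Wolff–Kishner reduction (Huang–Minlon procedure) removes the C1 carbonyl that served steps 2 and 3; the vinyl group on the quaternary carbon cannot move into conjugation, both acetals are base-stable, and neither C5 (β to the carbonyl) nor C10 (quaternary) can epimerise.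

Step 6
Reactants: 13 (7S,8S)-7-(4,4-dimethoxybutyl)-8-ethenyl-3,3,8-trimethyl-2,4-dioxaspiro[5.5]undecane
Product: 14 4-[(7S,8S)-8-ethenyl-3,3,8-trimethyl-2,4-dioxaspiro[5.5]undecan-7-yl]butanal
Conditions: Amberlyst-15 (cat.), acetone, H2O (2 equiv), 20 °C
Reagents that add atoms: water, O
Why: Acid-catalysed transacetalisation: the acyclic dimethyl acetal should be exchanged in the large excess of acetone, while the same excess holds the 1,3-dioxane acetonide in place.

Step 7
Reactants: 15 2-(bromomethyl)prop-2-enoic acid; 16 sodium benzenesulfinate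
Product: 17 2-[(phenylsulfonyl)methyl]prop-2-enoic acid
Conditions: 16 (1.5 equiv), MeOH, 65 °C; then aq. HCl
Reagents that add atoms: none
Why: SN2/SN2′ substitution of the allylic bromide by the S-nucleophilic sulfinate; both pathways give the same allyl sulfone.

Step 8
Reactants: 17 2-[(phenylsulfonyl)methyl]prop-2-enoic acid; 18 prop-2-en-1-ol
Product: 19 prop-2-enyl 2-[(phenylsulfonyl)methyl]prop-2-enoate
Conditions: 18 (5 equiv), TsOH·H2O (5 mol%), benzene, reflux, Dean–Stark
Reagents that add atoms: none
Why: Fischer esterification with azeotropic removal of water; the absence of base avoids isomerisation of the allyl sulfone to the vinyl sulfone.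

Step 9
Reactants: 14 4-[(7S,8S)-8-ethenyl-3,3,8-trimethyl-2,4-dioxaspiro[5.5]undecan-7-yl]butanal; 19 prop-2-enyl 2-[(phenylsulfonyl)methyl]prop-2-enoate
Product: 20 prop-2-enyl 4-[(4a'S,5'R,6'S,8a'S)-6'-formyl-2,2,4a'-trimethyloctahydro-2'H-spiro[1,3-dioxane-5,1'-naphthalen]-5'-yl]-2-methylidenebutanoate (labdane numbering 5S,8S,9R,10S)
Conditions: Ir[dF(CF3)ppy]2(dtbbpy)PF6 (1 mol%), (2R,5R)-5-benzyl-2-tert-butyl-3-methylimidazolidin-4-one·CF3CO2H (20 mol%), 19 (2.5 equiv), 2,6-lutidine (1 equiv), H2O (5 equiv), DME, blue LEDs, 20 °C; then DBU (10 mol%), CH2Cl2, 20 °C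
Reagents that add atoms: none
Why: Proposed new method: condensation of 14 with the imidazolidinone gives the C8=C17 enamine, which photoexcited trivalent iridium oxidises to an electrophilic three-π-electron enaminyl radical; C8 then attacks C9 of the electron-rich vinyl group, and the nucleophilic primary C11 radical adds to the electron-poor acrylate 19 and expels PhSO2• by β-scission, which divalent iridium reduces to sulfinate so that the cycle is redox-neutral before the iminium ion is hydrolysed. The closest known reaction types are the photoredox/enamine α-alkylation of aldehydes with unactivated olefins (intramolecular exo closures ended by a thiol hydrogen-atom donor) and the allylation of alkyl radicals by 2-(sulfonylmethyl)acrylates; the new element is their merger into a polarity-alternating relay without a hydrogen-atom donor. Ring B closes in the 6-exo-trig mode through a chair transition state trans-fused to the ring-A chair, which is possible because C6 and C9 are trans-diequatorial on ring A. C9 is set by this chair (C11 pseudo-equatorial, H-9 axial and anti to the axial C20 methyl group), and C8 by the pseudo-equatorial iminium carbon; any axial 8-epimer should be equilibrated by DBU, because an axial formyl group would be syn-diaxial to C20. The step needs 6-exo over 7-endo closure and ring closure before intermolecular capture: the first is secured by stereoelectronics and the preorganised trans arms, the second by the polarity mismatch between the electrophilic enaminyl radical and electron-poor 19, whereas the C11 alkyl radical is polarity-matched to 19.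

Step 10
Reactants: 20 prop-2-enyl 4-[(4a'S,5'R,6'S,8a'S)-6'-formyl-2,2,4a'-trimethyloctahydro-2'H-spiro[1,3-dioxane-5,1'-naphthalen]-5'-yl]-2-methylidenebutanoate
Product: 21 (4a'S,5'R,6'S,8a'S)-2,2,4a'-trimethyl-5'-[2-(2-oxo-2,5-dihydrofuran-3-yl)ethyl]octahydro-2'H-spiro[1,3-dioxane-5,1'-naphthalene]-6'-carbaldehyde
Conditions: second-generation Grubbs catalyst (H2IMes)(PCy3)Cl2Ru=CHPh (5 mol%), toluene (0.005 M), 80 °C
Reagents that add atoms: none
Why: Ring-closing metathesis of an allyl 2-alkylacrylate is a standard entry to α-substituted butenolides; the ruthenium carbene tolerates the aldehyde and no stereocentre is touched.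

Step 11
Reactants: 21 (4a'S,5'R,6'S,8a'S)-2,2,4a'-trimethyl-5'-[2-(2-oxo-2,5-dihydrofuran-3-yl)ethyl]octahydro-2'H-spiro[1,3-dioxane-5,1'-naphthalene]-6'-carbaldehyde
Product: 22 (1R,2S,4aS,8aS)-5,5-bis(hydroxymethyl)-8a-methyl-1-[2-(2-oxo-2,5-dihydrofuran-3-yl)ethyl]decahydronaphthalene-2-carbaldehyde
Conditions: AcOH–H2O–THF (3:1:1), 40 °C
Reagents that add atoms: none
Why: Acid-catalysed acetonide hydrolysis; the equatorial C8 aldehyde is already the thermodynamic epimer and the butenolide is stable to mild aqueous acid.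

**Compound list**
1 | (2,2-dimethyl-1,3-dioxan-5-yl)methanol | OCC1COC(C)(C)OC1 | starting material
2 | 2,2-dimethyl-1,3-dioxane-5-carbaldehyde | O=CC1COC(C)(C)OC1 | intermediate
3 | pent-1-en-3-one (ethyl vinyl ketone) | CCC(=O)C=C | starting material
4 | 2,2-dimethyl-5-(3-oxopentyl)-1,3-dioxane-5-carbaldehyde (keto aldehyde) | CCC(=O)CCC1(C=O)COC(C)(C)OC1 | intermediate
5 | 3,3,8-trimethyl-2,4-dioxaspiro[5.5]undec-7-en-9-one | CC1=CC2(CCC1=O)COC(C)(C)OC2 | intermediate
6 | 4-chloro-1,1-dimethoxybutane | COC(CCCCl)OC | starting material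
7 | acetaldehyde | CC=O | starting material
8 | (4,4-dimethoxybutyl)magnesium chloride (Grignard reagent) | COC(CCC[Mg]Cl)OC | intermediate
9 | chloromagnesium (7R)-7-(4,4-dimethoxybutyl)-3,3,8-trimethyl-2,4-dioxaspiro[5.5]undec-8-en-9-olate (magnesium enolate) | CC1=C(O[Mg]Cl)CCC2(COC(C)(C)OC2)[C@H]1CCCC(OC)OC | intermediate
10 | (7R,8R)-7-(4,4-dimethoxybutyl)-8-(1-hydroxyethyl)-3,3,8-trimethyl-2,4-dioxaspiro[5.5]undecan-9-one (carbinol epimers) | C[C@@]1(C(C)O)C(=O)CCC2(COC(C)(C)OC2)[C@H]1CCCC(OC)OC | intermediate
11 | (7R,8S)-7-(4,4-dimethoxybutyl)-8-ethenyl-3,3,8-trimethyl-2,4-dioxaspiro[5.5]undecan-9-one | C[C@@]1(C=C)C(=O)CCC2(COC(C)(C)OC2)[C@H]1CCCC(OC)OC | intermediate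
12 | hydrazone of 11 | C[C@@]1(C=C)C(=NN)CCC2(COC(C)(C)OC2)[C@H]1CCCC(OC)OC | intermediate
13 | (7S,8S)-7-(4,4-dimethoxybutyl)-8-ethenyl-3,3,8-trimethyl-2,4-dioxaspiro[5.5]undecane | C[C@@]1(C=C)CCCC2(COC(C)(C)OC2)[C@H]1CCCC(OC)OC | intermediate
14 | 4-[(7S,8S)-8-ethenyl-3,3,8-trimethyl-2,4-dioxaspiro[5.5]undecan-7-yl]butanal | C[C@@]1(C=C)CCCC2(COC(C)(C)OC2)[C@H]1CCCC=O | intermediate
15 | 2-(bromomethyl)prop-2-enoic acid | OC(=O)C(=C)CBr | starting material
16 | sodium benzenesulfinate | [Na+].[O-]S(=O)c1ccccc1 | starting material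
17 | 2-[(phenylsulfonyl)methyl]prop-2-enoic acid | OC(=O)C(=C)CS(=O)(=O)c1ccccc1 | intermediate
18 | prop-2-en-1-ol | OCC=C | starting material
19 | prop-2-enyl 2-[(phenylsulfonyl)methyl]prop-2-enoate | C=CCOC(=O)C(=C)CS(=O)(=O)c1ccccc1 | intermediate
20 | prop-2-enyl 4-[(4a'S,5'R,6'S,8a'S)-6'-formyl-2,2,4a'-trimethyloctahydro-2'H-spiro[1,3-dioxane-5,1'-naphthalen]-5'-yl]-2-methylidenebutanoate | C[C@@]12CCCC3(COC(C)(C)OC3)[C@H]1CC[C@H](C=O)[C@H]2CCC(=C)C(=O)OCC=C | intermediate
21 | (4a'S,5'R,6'S,8a'S)-2,2,4a'-trimethyl-5'-[2-(2-oxo-2,5-dihydrofuran-3-yl)ethyl]octahydro-2'H-spiro[1,3-dioxane-5,1'-naphthalene]-6'-carbaldehyde | C[C@@]12CCCC3(COC(C)(C)OC3)[C@H]1CC[C@H](C=O)[C@H]2CCC1=CCOC1=O | intermediate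
22 | (1R,2S,4aS,8aS)-5,5-bis(hydroxymethyl)-8a-methyl-1-[2-(2-oxo-2,5-dihydrofuran-3-yl)ethyl]decahydronaphthalene-2-carbaldehyde | C[C@@]12CCCC(CO)(CO)[C@H]1CC[C@H](C=O)[C@H]2CCC1=CCOC1=O | target

**Step count**
Total: 11 steps. Longest linear sequence: 9 steps (steps 1–6 and 9–11, from 1); steps 7 and 8 form a two-step side branch to 19.

**Steps most likely to fail**

Step 9 (Proposed new method). Ring closure may be outrun by bimolecular events: two-electron Michael addition of the enamine to 19, or capture of the phenylsulfonyl radical by the enamine. Closure may also go 7-endo at C11, or with poor facial discrimination at C9. The fallback uses known reaction types only, sets out from 13 and comes back at 21. Stille coupling of 3-bromofuran-2(5H)-one with allyltributylstannane (Pd(PPh3)4, toluene, 90 °C) would give 3-(prop-2-enyl)furan-2(5H)-one F1. Cross-metathesis of the vinyl group of 13 with F1 (second-generation Hoveyda–Grubbs catalyst (H2IMes)Cl2Ru=CH(2-iPrO-C6H4), CH2Cl2, 40 °C) would give (7S,8S)-7-(4,4-dimethoxybutyl)-3,3,8-trimethyl-8-[(1E)-3-(2-oxo-2,5-dihydrofuran-3-yl)prop-1-enyl]-2,4-dioxaspiro[5.5]undecane F2, which already carries C12–C16. Acetal exchange as in step 6 would give 4-[(7S,8S)-3,3,8-trimethyl-8-[(1E)-3-(2-oxo-2,5-dihydrofuran-3-yl)prop-1-enyl]-2,4-dioxaspiro[5.5]undecan-7-yl]butanal F3. F3 would then be cyclised by the established three-catalyst α-alkylation of aldehydes with olefins (Ir[dF(CF3)ppy]2(dtbbpy)PF6, the same imidazolidinone salt, 2,4,6-triisopropylbenzenethiol as hydrogen-atom donor, DME, blue LEDs). The C8 enaminyl radical closes 6-exo onto C9 and the thiol quenches the C11 radical, which gives 21 directly.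

Step 3. Conjugate addition at the neopentyl β-carbon C5 of the α-methyl enone may be slow, which would allow 1,2-addition and erode facial selectivity, and the aldol at the congested C10 may revert. The fallback sets out from 2 and comes back at 10. Robinson annulation of 2 with but-3-en-2-one under the conditions of step 2 would give 3,3-dimethyl-2,4-dioxaspiro[5.5]undec-7-en-9-one F4, a 4,4-disubstituted cyclohexenone without α-substituent and thus a well-behaved substrate class for copper-catalysed asymmetric Grignard addition. Addition of 8 and trapping of the enolate with iodomethane (DMPU) would give (7S,8S)-7-(4,4-dimethoxybutyl)-3,3,8-trimethyl-2,4-dioxaspiro[5.5]undecan-9-one F5; its C10 configuration is irrelevant. Deprotonation with LiHMDS (0.95 equiv, THF, 0 → 20 °C, equilibration to the more substituted enolate) and addition of acetaldehyde at −78 °C, again anti to the C5 chain, would give 10.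

Step 5. At 200 °C in strong base the hydrazone may form incompletely next to the quaternary C10, and the vinyl group may be lost to diimide if air enters. The fallback sets out from 11 and comes back at 13. Condensation with 4-methylbenzenesulfonohydrazide (MeOH, 60 °C) would give N'-[(7S,8S)-7-(4,4-dimethoxybutyl)-8-ethenyl-3,3,8-trimethyl-2,4-dioxaspiro[5.5]undecan-9-ylidene]-4-methylbenzenesulfonohydrazide F6. Hydride reduction with catecholborane (CHCl3, 0 °C) followed by NaOAc·3H2O at 60 °C would fragment it to 13 below 70 °C.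

**Further compounds**
F1 | step 9 | 3-(prop-2-enyl)furan-2(5H)-one | C=CCC1=CCOC1=O
F2 | step 9 | (7S,8S)-7-(4,4-dimethoxybutyl)-3,3,8-trimethyl-8-[(1E)-3-(2-oxo-2,5-dihydrofuran-3-yl)prop-1-enyl]-2,4-dioxaspiro[5.5]undecane | C[C@@]1(/C=C/CC2=CCOC2=O)CCCC3(COC(C)(C)OC3)[C@H]1CCCC(OC)OC
F3 | step 9 | 4-[(7S,8S)-3,3,8-trimethyl-8-[(1E)-3-(2-oxo-2,5-dihydrofuran-3-yl)prop-1-enyl]-2,4-dioxaspiro[5.5]undecan-7-yl]butanal | C[C@@]1(/C=C/CC2=CCOC2=O)CCCC3(COC(C)(C)OC3)[C@H]1CCCC=O
F4 | step 3 | 3,3-dimethyl-2,4-dioxaspiro[5.5]undec-7-en-9-one | O=C1C=CC2(CC1)COC(C)(C)OC2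
F5 | step 3 | (7S,8S)-7-(4,4-dimethoxybutyl)-3,3,8-trimethyl-2,4-dioxaspiro[5.5]undecan-9-one | C[C@@H]1C(=O)CCC2(COC(C)(C)OC2)[C@H]1CCCC(OC)OC
F6 | step 5 | N'-[(7S,8S)-7-(4,4-dimethoxybutyl)-8-ethenyl-3,3,8-trimethyl-2,4-dioxaspiro[5.5]undecan-9-ylidene]-4-methylbenzenesulfonohydrazide | C[C@@]1(C=C)C(=NNS(=O)(=O)c2ccc(C)cc2)CCC3(COC(C)(C)OC3)[C@H]1CCCC(OC)OC
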